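**Plan**
- Retrosynthesis: the two ArCH2–C4 bonds joining ring B to the filicinic acid rings A and C are cut first (giving a bis(benzylic bromide) and two molecules of isobutyrylfilicinic acid). Ring B is then cut at C4–C5 and C1–C6 (2-pyranone 9 plus ynol ether 14), and the pyranone goes back to malonyl dichloride, a propanoate ketene acetal and isobutyryl chloride.
- Enabling feature: ring B is a benzene whose six substituents alternate C, O, C, O, C, O (C1 isobutyryl, C2–O, C3 arm, C4–O, C5 arm, C6–O). C1–C4 are the diene carbons C3–C6 of a 3-acyl-4,6-dimethoxy-5-methyl-2-pyranone and C5–C6 are the two carbons of 1-methoxypropyne, with donor and acceptor ends matched.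
- Forward order: pyranone ring (steps 1–4), ring B by [4+2] cycloaddition and CO2 loss (step 6), rings A and C as isobutyrylfilicinic acid from phloroglucinol (steps 8–9), union through the brominated C3/C5 methyl arms (steps 7 and 10), ether cleavage (step 11).
- Stereochemistry: the target has no stereocentre and no configured double bond, so nothing has to be controlled.

Key step: step 6

Remark: the β-triketone rings are drawn as the enol tautomer of the target SMILES; rings A and C are spectators of the ring B construction, so the arms pass through the cycloaddition as C-methyl groups and the unprotected outer rings are joined to them afterwards, which keeps acidic enols away from the ynol ether and the pyranone.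

**Step 1**
Reactants: 1 methyl propanoate
Product: 2 (E)-1-methoxy-1-(trimethylsilyloxy)prop-1-ene
Conditions: LiN(i-Pr)2, THF, −78 °C; Me3SiCl, −78 → 20 °C; non-aqueous work-up
Reagents that add atoms: chlorotrimethylsilane, C[Si](C)(C)Cl
Why: O-silylation of the lithium ester enolate gives the ketene silyl acetal (mainly E under these conditions; the geometry is lost in step 2).

**Step 2**
Reactants: 2 (E)-1-methoxy-1-(trimethylsilyloxy)prop-1-ene; 3 malonyl dichloride
Product: 5 4-hydroxy-6-methoxy-5-methyl-2H-pyran-2-one, via methyl 5-chloro-2-methyl-3,5-dioxopentanoate 4 (not isolated)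
Conditions: 3 (1.0 equiv), CH2Cl2, 2 added slowly at −78 → 0 °C; then 2,6-lutidine (1.0 equiv), 0 → 20 °C; non-aqueous work-up
Reagents that add atoms: none
Why: Proposed new method: one acid chloride of 3 should C-acylate the ketene silyl acetal with loss of Me3SiCl (the known acylation of ketene silyl acetals), and in the acid chloride 4 (or the acylketene the base makes from it) the only six-membered closure open is through the carbonyl oxygen of the methyl ester, after which loss of the C5 proton gives the 6-methoxy-2-pyranone; the closest known reactions are the cyclocondensation of ketone trimethylsilyl enol ethers with malonyl dichloride to 4-hydroxy-2-pyranones and the closure of homophthalic half-ester acid chlorides to 3-alkoxyisocoumarins.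

**Step 3**
Reactants: 5 4-hydroxy-6-methoxy-5-methyl-2H-pyran-2-one; 6 2-methylpropanoyl chloride (isobutyryl chloride)
Product: 8 4-hydroxy-6-methoxy-5-methyl-3-(2-methylpropanoyl)-2H-pyran-2-one, via 6-methoxy-5-methyl-2-oxo-2H-pyran-4-yl 2-methylpropanoate 7 (not isolated)
Conditions: 6, Et3N, CH2Cl2, 0 °C; then DMAP (0.2 equiv), 40 °C
Reagents that add atoms: none
Why: O-acylation of the vinylogous acid followed by DMAP-catalysed O-to-C acyl migration (Fries-type 1,3-shift, well known for 4-hydroxy-2-pyranones) places the acyl group on C3, the only unsubstituted ring carbon, where it is held as the chelated enol.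

**Step 4**
Reactants: 8 4-hydroxy-6-methoxy-5-methyl-3-(2-methylpropanoyl)-2H-pyran-2-one
Product: 9 4,6-dimethoxy-5-methyl-3-(2-methylpropanoyl)-2H-pyran-2-one
Conditions: Me2SO4 (1.5 equiv), K2CO3 (2 equiv), acetone, 50 °C
Reagents that add atoms: dimethyl sulfate, COS(=O)(=O)OC
Why: O-methylation of the acidic 4-hydroxyl with a hard electrophile is the standard way from 4-hydroxy- to 4-methoxy-2-pyranones, and C-methylation at the fully substituted C3 or C5 would cost the pyranone conjugation.

**Step 5**
Reactants: 10 2-chloro-1,1-dimethoxyethane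
Product: 14 1-methoxyprop-1-yne, via 1-chloro-2-methoxyethene 11 (not isolated), via methoxyethyne 12 (not isolated), via sodium methoxyethynide 13 (not isolated)
Conditions: NaNH2 (3 equiv), liquid NH3, −33 °C; MeI, −33 °C; NH3 evaporated, H2O, distillation
Reagents that add atoms: iodomethane, CI
Why: Two base-induced eliminations (methanol, then HCl) and deprotonation give the sodium alkoxyacetylide in one pot, which is C-methylated; this is the classical preparation of 1-alkoxy-1-alkynes from α-chloroacetals.

**Step 6**
Reactants: 9 4,6-dimethoxy-5-methyl-3-(2-methylpropanoyl)-2H-pyran-2-one; 14 1-methoxyprop-1-yne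
Product: 16 1-(2,4,6-trimethoxy-3,5-dimethylphenyl)-2-methylpropan-1-one, via 1,5,8-trimethoxy-6,7-dimethyl-4-(2-methylpropanoyl)-2-oxabicyclo[2.2.2]octa-5,7-dien-3-one 15 (not isolated)
Conditions: 14 (4 equiv), toluene, 110 °C, sealed tube
Reagents that add atoms: none
Why: Inverse-electron-demand Diels–Alder reaction: the 3-acyl group and the lactone carbonyl make C3=C4–C5=C6 of 9 an electron-poor diene with C6 as acceptor terminus, so the nucleophilic methyl-bearing carbon of 14 bonds to C6 and its methoxy-bearing carbon to C3, forming C4–C5 and C1–C6 of ring B in one asynchronous [4+2] step. The bridged lactone 15 then loses CO2 by retro-[4+2], and ring B arrives aromatic with acyl, O, C, O, C, O around it. The closest known reaction type is the cycloaddition of acceptor-substituted 2-pyranones with ynamines and alkynyl ethers followed by decarboxylative aromatisation. Ring B closes by intermolecular [4+2] cycloaddition; no stereocentre is created, since the two bridgeheads of the mirror-symmetric adduct 15 become arene carbons. The selectivity needed is regiochemical and rests on the matched polarisation of the two partners; the methyl ynol ether cannot lose an alkene by retro-ene reaction, so the temperature can be raised as far as the doubly alkoxylated pyranone requires.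

**Step 7**
Reactants: 16 1-(2,4,6-trimethoxy-3,5-dimethylphenyl)-2-methylpropan-1-one
Product: 17 1-[3,5-bis(bromomethyl)-2,4,6-trimethoxyphenyl]-2-methylpropan-1-one
Conditions: NBS (2.1 equiv), AIBN (5 mol %), PhCF3, 80 °C
Reagents that add atoms: N-bromosuccinimide, O=C1CCC(=O)N1Br
Why: Wohl–Ziegler radical bromination can only attack side chains on the fully substituted ring, and the electrophilic bromine atom should prefer the two electron-rich benzylic methyl groups over the methoxy C–H bonds and the α-C–H of the twisted ketone.

**Step 8**
Reactants: 18 phloroglucinol; 6 2-methylpropanoyl chloride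
Product: 19 1-(2,4,6-trihydroxyphenyl)-2-methylpropan-1-one
Conditions: AlCl3 (4 equiv), PhNO2, 25 → 65 °C; aq. HCl
Reagents that add atoms: none
Why: Friedel–Crafts C-acylation of the highly activated arene, in which the first acyl group deactivates the ring against a second.

**Step 9**
Reactants: 19 1-(2,4,6-trihydroxyphenyl)-2-methylpropan-1-one
Product: 20 3,5-dihydroxy-6,6-dimethyl-2-(2-methylpropanoyl)cyclohexa-2,4-dien-1-one (isobutyrylfilicinic acid)
Conditions: NaOMe (3 equiv), MeI (2.5 equiv), MeOH, 0 → 25 °C; aq. HCl
Reagents that add atoms: iodomethane, CI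
Why: Two successive C-methylations of the phloroglucinolate at the same ring carbon (dearomatising alkylation) are the established route from acylphloroglucinols to acylfilicinic acids, with under- and over-methylated by-products to be separated.

**Step 10**
Reactants: 17 1-[3,5-bis(bromomethyl)-2,4,6-trimethoxyphenyl]-2-methylpropan-1-one; 20 isobutyrylfilicinic acid (2.3 equiv)
Product: 21 4,4'-{[2,4,6-trimethoxy-5-(2-methylpropanoyl)-1,3-phenylene]bis(methylene)}bis[3,5-dihydroxy-6,6-dimethyl-2-(2-methylpropanoyl)cyclohexa-2,4-dien-1-one]
Conditions: ZnBr2 (20 mol %), CH2Cl2, 0 → 25 °C, N2 sweep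
Reagents that add atoms: none
Why: The 2,4,6-trimethoxybenzylic bromides ionise readily and the cations should be captured by the enol carbon C4 of 20, its only ring C–H (Lewis-acid-promoted SN1 C-benzylation of a cyclic 1,3-dione), while any O-benzyl enol ether would re-ionise and end as the C-alkylated product.

**Step 11**
Reactants: 21 ring B trimethyl ether of the target
Product: 22 4,4'-{[2,4,6-trihydroxy-5-(2-methylpropanoyl)-1,3-phenylene]bis(methylene)}bis[3,5-dihydroxy-6,6-dimethyl-2-(2-methylpropanoyl)cyclohexa-2,4-dien-1-one] (onind)
Conditions: BBr3 (10 equiv), CH2Cl2, −78 → 0 °C; H2O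
Reagents that add atoms: none
Why: Lewis-acid cleavage of the three aryl methyl ethers (the two beside the ketone assisted by chelation) should leave the methylene bridges intact, because rings A and C carry no ether and the boron-complexed ring B is too electron-poor to expel an arm.

**Compound list**
1 | methyl propanoate | CCC(=O)OC | starting material
2 | (E)-1-methoxy-1-(trimethylsilyloxy)prop-1-ene | C/C=C(/O[Si](C)(C)C)OC | intermediate
3 | malonyl dichloride | O=C(Cl)CC(Cl)=O | starting material
4 | methyl 5-chloro-2-methyl-3,5-dioxopentanoate (racemic) | COC(=O)C(C)C(=O)CC(Cl)=O | intermediate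
5 | 4-hydroxy-6-methoxy-5-methyl-2H-pyran-2-one | COC1=C(C)C(O)=CC(=O)O1 | intermediate
6 | 2-methylpropanoyl chloride (isobutyryl chloride) | CC(C)C(Cl)=O | starting material
7 | 6-methoxy-5-methyl-2-oxo-2H-pyran-4-yl 2-methylpropanoate | COC1=C(C)C(OC(=O)C(C)C)=CC(=O)O1 | intermediate
8 | 4-hydroxy-6-methoxy-5-methyl-3-(2-methylpropanoyl)-2H-pyran-2-one | CC(C)C(=O)C1=C(O)C(C)=C(OC)OC1=O | intermediate
9 | 4,6-dimethoxy-5-methyl-3-(2-methylpropanoyl)-2H-pyran-2-one | CC(C)C(=O)C1=C(OC)C(C)=C(OC)OC1=O | intermediate
10 | 2-chloro-1,1-dimethoxyethane | ClCC(OC)OC | starting material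
11 | 1-chloro-2-methoxyethene (E/Z mixture) | ClC=COC | intermediate
12 | methoxyethyne | COC#C | intermediate
13 | sodium methoxyethynide | [Na+].[C-]#COC | intermediate
14 | 1-methoxyprop-1-yne | CC#COC | intermediate
15 | 1,5,8-trimethoxy-6,7-dimethyl-4-(2-methylpropanoyl)-2-oxabicyclo[2.2.2]octa-5,7-dien-3-one (achiral, mirror plane through the lactone bridge) | O=C1OC2(OC)C(C)=C(OC)C1(C(=O)C(C)C)C(OC)=C2C | intermediate
16 | 1-(2,4,6-trimethoxy-3,5-dimethylphenyl)-2-methylpropan-1-one | CC(C)C(=O)c1c(OC)c(C)c(OC)c(C)c1OC | intermediate
17 | 1-[3,5-bis(bromomethyl)-2,4,6-trimethoxyphenyl]-2-methylpropan-1-one | CC(C)C(=O)c1c(OC)c(CBr)c(OC)c(CBr)c1OC | intermediate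
18 | phloroglucinol (benzene-1,3,5-triol) | Oc1cc(O)cc(O)c1 | starting material
19 | 1-(2,4,6-trihydroxyphenyl)-2-methylpropan-1-one | CC(C)C(=O)c1c(O)cc(O)cc1O | intermediate
20 | 3,5-dihydroxy-6,6-dimethyl-2-(2-methylpropanoyl)cyclohexa-2,4-dien-1-one (isobutyrylfilicinic acid) | CC(C)C(=O)C1=C(O)C=C(O)C(C)(C)C1=O | intermediate
21 | ring B 2,4,6-tri-O-methyl ether of the target | CC(C)C(=O)c1c(OC)c(CC2=C(O)C(C)(C)C(=O)C(C(=O)C(C)C)=C2O)c(OC)c(CC2=C(O)C(C)(C)C(=O)C(C(=O)C(C)C)=C2O)c1OC | intermediate
22 | onind | CC(C)C(=O)C1=C(O)C(Cc2c(O)c(CC3=C(O)C(C)(C)C(=O)C(C(=O)C(C)C)=C3O)c(O)c(C(=O)C(C)C)c2O)=C(O)C(C)(C)C1=O | target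

**Count and risks**
Total: 11 steps. Longest linear sequence: 8 steps (1, 2, 3, 4, 6, 7, 10, 11).

Step 2 (Proposed new method): the bifunctional acid chloride may acylate two molecules of 2 or condense with itself before the ring closes, and the HCl set free may strip the 6-O-methyl group. The fallback uses known chemistry, sets out from 2 and comes back at 5. Compound 2 is acylated with the monofunctional benzyl 3-chloro-3-oxopropanoate F1 (from benzyl hydrogen malonate and oxalyl chloride) to give 5-benzyl 1-methyl 2-methyl-3-oxopentanedioate F2. Hydrogenolysis (H2, Pd/C, EtOAc) frees 5-methoxy-4-methyl-3,5-dioxopentanoic acid F3. Oxalyl chloride at 0 °C turns this into 4, and 2,6-lutidine closes it to 5, as homophthalic half-ester chlorides close to 3-alkoxyisocoumarins.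

Step 6: the two methoxy groups may leave the pyranone too electron-rich to react before the ynol ether oligomerises, or the ynol ether may add at C4 (conjugate addition or hetero-Diels–Alder across the acyl enone) instead of C6. The fallback goes from 9 back to 16. The more nucleophilic and thermally robust ketene acetal 1,1-dimethoxyprop-1-ene F4 (from 1,1,1-trimethoxypropane by elimination of methanol with Me3SiOTf and i-Pr2NEt) serves as the two-carbon partner in toluene at 120–140 °C. The adduct 1,5,8,8-tetramethoxy-6,7-dimethyl-4-(2-methylpropanoyl)-2-oxabicyclo[2.2.2]oct-5-en-3-one F5 should lose CO2 to 1-(2,4,6,6-tetramethoxy-3,5-dimethylcyclohexa-1,3-dien-1-yl)-2-methylpropan-1-one F6, which aromatises to 16 by loss of methanol. This is the well-known cycloaddition of acceptor 2-pyranones with 1,1-dialkoxyalkenes.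

Step 7: the twofold radical bromination may stop at the monobromide, run on to dibromomethyl groups or attack the isobutyryl methine, and the bis(benzylic bromide) may solvolyse on handling. The fallback goes from 16 back to 21 and oxidises the side chains by electron transfer instead of hydrogen abstraction. DDQ in acetic acid at 60–80 °C (the benzylic acetoxylation known for polymethyl- and methoxy-methylbenzenes) should give [2,4,6-trimethoxy-5-(2-methylpropanoyl)-1,3-phenylene]bis(methylene) diacetate F7, a storable cation precursor. With 20 and BF3·OEt2 in CH2Cl2 this should give 21 directly.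

**Further compounds**
F1 | step 2 | benzyl 3-chloro-3-oxopropanoate | O=C(Cl)CC(=O)OCc1ccccc1
F2 | step 2 | 5-benzyl 1-methyl 2-methyl-3-oxopentanedioate (racemic) | COC(=O)C(C)C(=O)CC(=O)OCc1ccccc1
F3 | step 2 | 5-methoxy-4-methyl-3,5-dioxopentanoic acid (racemic) | COC(=O)C(C)C(=O)CC(=O)O
F4 | step 6 | 1,1-dimethoxyprop-1-ene | CC=C(OC)OC
F5 | step 6 | 1,5,8,8-tetramethoxy-6,7-dimethyl-4-(2-methylpropanoyl)-2-oxabicyclo[2.2.2]oct-5-en-3-one (racemic, both epimers at C7) | O=C1OC2(OC)C(C)=C(OC)C1(C(=O)C(C)C)C(OC)(OC)C2C
F6 | step 6 | 1-(2,4,6,6-tetramethoxy-3,5-dimethylcyclohexa-1,3-dien-1-yl)-2-methylpropan-1-one (racemic) | CC(C)C(=O)C1=C(OC)C(C)=C(OC)C(C)C1(OC)OC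
F7 | step 7 | [2,4,6-trimethoxy-5-(2-methylpropanoyl)-1,3-phenylene]bis(methylene) diacetate | CC(C)C(=O)c1c(OC)c(COC(C)=O)c(OC)c(COC(C)=O)c1OC
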